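**Target:** (2S)-5,7-dihydroxy-2-(8-hydroxy-2,2-dimethyl-2H-chromen-6-yl)chroman-4-one. The SMILES was re-read as a 5,7-dihydroxyflavanone with a 2,2-dimethylpyran fused at O4'/C5', a free 3'-OH, and C2 = S.

**Assumptions (one line each):**
- (2S)-Naringenin of ≥98% ee is purchased (ee checked by chiral HPLC on receipt).
- tert-Butyl (2-methylbut-3-en-2-yl) carbonate is purchased; if not, it is one step from 2-methylbut-3-en-2-ol and Boc2O.

## Retrosynthetic overview

1. Target ⇒ (2S)-5'-prenyleriodictyol (9): the pyran ring is formed last, by anodic catechol → o-quinone → o-quinone methide → oxa-6π closure (O4'–CMe2 bond).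
2. 9 ⇒ 3'-prenyl-4'-phenol 6: the second B-ring oxygen is put on the only free ortho carbon by phenol ortho-oxygenation.
3. 6 ⇒ 7-O-MOM-naringenin (3): O-tert-prenylation then aromatic Claisen; the 4-hydroxyphenyl ring is symmetric, so there is no regiochemical choice.
4. The A/C rings and the C2 stereocentre come intact from (2S)-naringenin (1); no ring other than the pyran is built.

## Route

**Step 1**
Reactants: 1, (2S)-naringenin; 2, chloromethyl methyl ether (MOMCl)
Product: 3, (2S)-5-hydroxy-2-(4-hydroxyphenyl)-7-(methoxymethoxy)chroman-4-one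
Conditions: MOMCl (1.05 equiv), i-Pr2NEt (1.2 equiv), DMF/CH2Cl2, 0 °C → rt
Reagents that add atoms: MOMCl, COCCl
Why: Selective phenol O-alkylation (Williamson type): 7-OH is the most acidic phenol (para to C=O), 5-OH is locked in the C=O hydrogen bond and 4'-OH is about 3 pKa units weaker; C2 is not touched.

**Step 2**
Reactants: 3; 4, tert-butyl (2-methylbut-3-en-2-yl) carbonate
Product: 6, (2S)-5-hydroxy-2-[4-hydroxy-3-(3-methylbut-2-en-1-yl)phenyl]-7-(methoxymethoxy)chroman-4-one, via the non-isolated aryl 1,1-dimethylallyl ether 5
Conditions: Pd(PPh3)4 (3 mol%), 4 (1.3 equiv), THF, 0 °C → rt; filter through Florisil; PhMe, 105 °C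
Reagents that add atoms: carbonate 4, CC(C)(C)OC(=O)OC(C)(C)C=C (delivers C5H9)
Why: Tsuji–Trost O-tert-prenylation of the only free non-chelated phenol gives ether 5, and the aromatic Claisen [3,3] shift then delivers a normal prenyl group to an ortho carbon (para is blocked and the two ortho positions are equivalent, so one regioisomer); conditions are neutral, so C2 is unaffected.

**Step 3**
Reactants: 6; 7, 2-iodoxybenzoic acid (IBX, used as stabilised SIBX)
Product: 8, (2S)-2-[3,4-dihydroxy-5-(3-methylbut-2-en-1-yl)phenyl]-5-hydroxy-7-(methoxymethoxy)chroman-4-one (B ring renumbered)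
Conditions: IBX (1.1 equiv), DMF, 0 °C → rt; then aq. ascorbic acid, 0 °C
Reagents that add atoms: IBX, OI1(=O)OC(=O)c2ccccc12 (delivers one O)
Why: IBX phenol ortho-oxygenation (aryloxy-iodane, intramolecular O transfer) can only go to the one unsubstituted ortho carbon of the 2,4-dialkylphenol, and the o-quinone is reduced at once to the catechol before it can isomerise or be over-oxidised; the chelated, acyl-deactivated A-ring phenol and C2 do not react.

**Step 4**
Reactants: 8
Product: 9, (2S)-2-[3,4-dihydroxy-5-(3-methylbut-2-en-1-yl)phenyl]-5,7-dihydroxychroman-4-one (5'-prenyleriodictyol)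
Conditions: TMSOTf, 2,2'-bipyridyl, CH2Cl2, 0 °C → rt; then H2O
Reagents that add atoms: none
Why: Non-protic aryl MOM cleavage (silyl triflate/bipyridyl, via a bipyridinium methyl ether hydrolysed on work-up) avoids the acid that would cyclise the o-prenylcatechol to a chroman; transient aryl TMS ethers fall off in the aqueous work-up and C2 is untouched.

**Step 5**
Reactants: 9
Product: 10, target, (2S)-5,7-dihydroxy-2-(8-hydroxy-2,2-dimethyl-2H-chromen-6-yl)chroman-4-one
Conditions: divided cell, graphite-felt anode, Pt cathode, +0.45 V vs Ag/AgCl (about 2.1 F/mol), 0.1 M LiClO4, MeCN/phosphate buffer pH 6.5 (1:1), 5 mM, N2, 0 °C; then rt 30 min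
Reagents that add atoms: none (net loss of 2 H)
Why: Proposed new method: anodic, catechol-selective 2e⁻/2H⁺ oxidation gives the 3-prenyl-o-quinone; buffer-catalysed vinylogous enolisation of its benzylic/allylic CH2 (through C3'=O) gives the vinyl o-quinone methide, which closes by thermal oxa-6π electrocyclisation onto O4' (the carbonyl next to the prenyl group), so the pyran oxygen and the free 3'-OH are fixed by connectivity. The potential is chosen from expected values (not measured) to sit below the monophenol product and the A ring, so the oxidation should stop after one turnover. The closest known chemistry is Ag2O/DDQ or amine-mediated prenyl-(hydro)quinone → chromenol cyclisation and anodic catechol → o-quinone ECE annulations. No stereocentre is formed.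

## Compound list

1 | (2S)-naringenin | Oc1ccc(cc1)[C@@H]1CC(=O)c2c(O)cc(O)cc2O1 | starting material
2 | chloromethyl methyl ether | COCCl | starting material
3 | 7-O-MOM-(2S)-naringenin | Oc1ccc(cc1)[C@@H]1CC(=O)c2c(O)cc(OCOC)cc2O1 | intermediate
4 | tert-butyl (2-methylbut-3-en-2-yl) carbonate | CC(C)(C)OC(=O)OC(C)(C)C=C | starting material
5 | 7-O-MOM-4'-O-(2-methylbut-3-en-2-yl)-(2S)-naringenin | C=CC(C)(C)Oc1ccc(cc1)[C@@H]1CC(=O)c2c(O)cc(OCOC)cc2O1 | intermediate (not isolated)
6 | 7-O-MOM-3'-prenyl-(2S)-naringenin | CC(C)=CCc1cc(ccc1O)[C@@H]1CC(=O)c2c(O)cc(OCOC)cc2O1 | intermediate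
7 | 2-iodoxybenzoic acid (IBX) | OI1(=O)OC(=O)c2ccccc12 | starting material (reagent)
8 | 7-O-MOM-5'-prenyl-(2S)-eriodictyol | CC(C)=CCc1cc(cc(O)c1O)[C@@H]1CC(=O)c2c(O)cc(OCOC)cc2O1 | intermediate
9 | 5'-prenyl-(2S)-eriodictyol | CC(C)=CCc1cc(cc(O)c1O)[C@@H]1CC(=O)c2c(O)cc(O)cc2O1 | intermediate
10 | (2S)-5,7-dihydroxy-2-(8-hydroxy-2,2-dimethyl-2H-chromen-6-yl)chroman-4-one | CC1(C)C=Cc2cc([C@@H]3CC(=O)c4c(O)cc(O)cc4O3)cc(O)c2O1 | target

## Step count and risks

Total steps: 5 (6 if carbonate 4 has to be made). Longest linear sequence: 5.

Steps most likely to fail: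

1. **Step 5 (proposed new anodic cyclisation).** Risks: the o-quinone may instead isomerise through C2–H to a p-quinone methide (erosion of ee; check by chiral HPLC), couple with an A ring, or the product may be over-oxidised. Fallback, known chemistry: drop the electrochemical step and the catechol isolation. Oxidise phenol 6 with IBX to the o-quinone and add Et3N in the same flask to trigger the known prenylquinone → quinone methide → chromene isomerisation, then remove MOM.
2. **Step 3 (IBX ortho-oxygenation).** Risks: in-flask isomerisation of the prenyl-o-quinone followed by I(V) over-oxidation, or attack at the chelated A-ring phenol. Fallback: Mg-mediated ortho-formylation (MgCl2, Et3N, paraformaldehyde) at the single free ortho position, then Dakin oxidation to the catechol.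
3. **Step 2 (Pd O-tert-prenylation/Claisen).** Risks: linear O-prenyl ether, Pd-mediated C-allylation, or re-ionisation of ether 5 on heating. Fallback: O-propargylation of 3 with 3-chloro-3-methylbut-1-yne (K2CO3, KI, CuI), Lindlar semi-hydrogenation to the same ether 5, then thermal Claisen.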